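**Retrosynthetic overview**

1. The bond between the methine carbon (CH–CH3) and C2 of the benzofuran is disconnected. This gives a chromene half that carries the (S) tertiary carbinol and a secondary iodide, and a 2‑lithiated benzofuran half. The halves are first joined through a temporary O–SiMe2 tether on the carbinol oxygen.
2. The key event (step 9) is a photoredox radical–polar crossover 1,5 shift of the benzofuran‑2‑yl group from silicon to the secondary carbon radical. Both iodide epimers give the same radical, so the step is stereoconvergent, and the carbinol center sets the methine center.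
3. Enabling feature: the carbinol oxygen is 1,3 to the methine carbon, which allows a six‑membered ipso transition state. The furan ring has an enol‑ether C2=C3 bond, so the radical adds at C2 (the carbon bearing silicon). The resulting C3 radical is benzylic to the benzo ring and para to the oxygen on C6, is easily oxidised, and the β‑silyl cation loses silicon to restore the furan ring.
4. Chromene half: pyran ring from 4‑hydroxy‑2‑methoxyacetophenone and prenal (step 4), carbinol by catalytic asymmetric allylboration (step 5), then intramolecular hydrosilylation/oxidation and iodination. Benzofuran half: furan ring by alkynylation and 5‑endo cyclisation of 5‑iodo‑2,4‑dihydroxyacetophenone (step 2), with phenol and acetyl masked as silyl ether and silyl enol ether.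
5. Ring order: furan ring (step 2) and pyran ring (step 4) are made on separate fragments. The temporary oxasilolane (step 6) and the transient spiro oxasilacyclohexane (step 9) are opened again, and one fluoride step (step 10) removes all silicon.

Key step: step 9

Assumption: iodination of 1 is taken to occur at C5, and the (S) diol catalyst of step 5 is taken to deliver allyl to the Si face of 9; if the sense of induction is the opposite one, the antipodal catalyst is used.

**Route**

Step 1
Reactants: 1 1-(2,4-dihydroxyphenyl)ethan-1-one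
Product: 2 1-(2,4-dihydroxy-5-iodophenyl)ethan-1-one
Conditions: ICl (1.05 equiv), AcOH, 20 °C
Reagents that add atoms: iodine monochloride, ClI
Why: Electrophilic aromatic iodination of a ring activated by two hydroxyl groups should go to C5 (ortho to the 4-OH and para to the hydrogen-bonded 2-OH), which is less hindered than C3 between the two oxygens.

Step 2
Reactants: 2 1-(2,4-dihydroxy-5-iodophenyl)ethan-1-one, 3 ethynyltrimethylsilane
Product: 5 1-(6-hydroxy-1-benzofuran-5-yl)ethan-1-one, via alkynylphenol 4 (not isolated)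
Conditions: PdCl2(PPh3)2 (2 mol %), CuI (4 mol %), Et3N, THF, 50 °C; then Bu4NF (2.5 equiv), 65 °C
Reagents that add atoms: none
Why: Sonogashira coupling of the aryl iodide is followed by fluoride desilylation and 5-endo-dig attack of the ortho phenoxide on the alkyne, which closes the furan ring while the chelated hydroxyl next to the acetyl group, which is not ortho to the alkyne, stays free.

Step 3
Reactants: 5 1-(6-hydroxy-1-benzofuran-5-yl)ethan-1-one
Product: 6 tert-butyl{[5-(1-{[tert-butyl(dimethyl)silyl]oxy}ethenyl)-1-benzofuran-6-yl]oxy}dimethylsilane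
Conditions: tBuMe2SiOTf (2.4 equiv), Et3N (3 equiv), CH2Cl2, 0 → 20 °C
Reagents that add atoms: tert-butyldimethylsilyl trifluoromethanesulfonate, CC(C)(C)[Si](C)(C)OS(=O)(=O)C(F)(F)F
Why: Silyl triflate and amine base silylate the phenol and convert the methyl ketone into its silyl enol ether by soft enolisation, which masks the acidic hydroxyl and the electrophilic acetyl group for the lithiation of step 8 and lets both be released by fluoride at the end.

Step 4
Reactants: 7 1-(4-hydroxy-2-methoxyphenyl)ethan-1-one, 8 3-methylbut-2-enal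
Product: 9 1-(7-methoxy-2,2-dimethyl-2H-chromen-6-yl)ethan-1-one (encecalin)
Conditions: PhB(OH)2 (1.2 equiv), AcOH (cat.), toluene, reflux (Dean–Stark)
Reagents that add atoms: none
Why: Phenylboronic acid-mediated ortho-hydroxyalkylation of the phenol by the enal gives an ortho-quinone methide that closes the pyran ring by oxa-6π electrocyclisation, and C5 (para to the methoxy group) should be attacked in preference to the hindered C3 between the two oxygens.

Step 5
Reactants: 9 1-(7-methoxy-2,2-dimethyl-2H-chromen-6-yl)ethan-1-one, 10 dipropan-2-yl prop-2-en-1-ylboronate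
Product: 11 (2S)-2-(7-methoxy-2,2-dimethyl-2H-chromen-6-yl)pent-4-en-2-ol
Conditions: (S)-3,3′-Br2-BINOL (15 mol %), PhCF3/toluene (3:1), −35 → 20 °C; aqueous work-up
Reagents that add atoms: none
Why: In this chiral-diol-catalysed allylboration of a ketone, exchange of an isopropoxy ligand for the binaphthol gives a more Lewis acidic chiral boronate that should deliver allyl through a closed chair transition state to the Si face of the aryl methyl ketone and so set the (S) tertiary carbinol.

Step 6
Reactants: 11 (2S)-2-(7-methoxy-2,2-dimethyl-2H-chromen-6-yl)pent-4-en-2-ol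
Product: 14 (2S)-2-(7-methoxy-2,2-dimethyl-2H-chromen-6-yl)pentane-2,4-diol (both C4 epimers), via hydrosilyl ether 12 (not isolated), via oxasilolane 13 (not isolated)
Conditions: HMe2SiCl, Et3N, DMAP (cat.), CH2Cl2, 0 °C; Pt2[(CH2=CHSiMe2)2O]3 (0.2 mol %), hexane, 50 °C; 30 % H2O2, KF, KHCO3, THF/MeOH, 40 °C
Reagents that add atoms: hydrogen peroxide, OO
Why: The hydrosilyl ether should undergo platinum-catalysed intramolecular 5-exo hydrosilylation of the terminal alkene only (the internal chromene alkene is inert), and Tamao–Fleming oxidation of the C–Si bond then gives the 1,3-diol, whose new secondary center needs no control because it is erased in step 9.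

Step 7
Reactants: 14 (2S)-2-(7-methoxy-2,2-dimethyl-2H-chromen-6-yl)pentane-2,4-diol
Product: 15 (2S)-4-iodo-2-(7-methoxy-2,2-dimethyl-2H-chromen-6-yl)pentan-2-ol (both C4 epimers)
Conditions: I2 (1.3 equiv), PPh3 (1.3 equiv), imidazole (2.5 equiv), CH2Cl2, 0 → 20 °C
Reagents that add atoms: iodine, II
Why: In this Appel iodination only the secondary hydroxyl should form the oxyphosphonium ion and be displaced by iodide, while the hindered tertiary benzylic hydroxyl stays untouched under the imidazole-buffered conditions.

Step 8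
Reactants: 15 (2S)-4-iodo-2-(7-methoxy-2,2-dimethyl-2H-chromen-6-yl)pentan-2-ol, 6 tert-butyl{[5-(1-{[tert-butyl(dimethyl)silyl]oxy}ethenyl)-1-benzofuran-6-yl]oxy}dimethylsilane
Product: 18 [6-{[tert-butyl(dimethyl)silyl]oxy}-5-(1-{[tert-butyl(dimethyl)silyl]oxy}ethenyl)-1-benzofuran-2-yl]{[(2S)-4-iodo-2-(7-methoxy-2,2-dimethyl-2H-chromen-6-yl)pentan-2-yl]oxy}dimethylsilane, via chlorosilyl ether 16 (not isolated), via 2-lithiobenzofuran 17 (not isolated)
Conditions: 15, Me2SiCl2 (5 equiv), Et3N (2 equiv), DMAP (cat.), CH2Cl2, 0 → 20 °C, filtered (pentane) and evaporated; 6, LiN(iPr)2 (1.05 equiv), THF, −78 °C; then 16, −78 → −20 °C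
Reagents that add atoms: dichlorodimethylsilane, C[Si](C)(Cl)Cl
Why: The tertiary alcohol is silylated by the small dichlorosilane used in excess, and the remaining Si–Cl bond is then substituted at −78 °C by the 2-lithiobenzofuran formed by deprotonation of the most acidic C2–H of 6, a substitution at silicon that should be far faster than any reaction of the aryllithium with the secondary iodide or the other silyl groups.

Step 9
Reactants: 18 [6-{[tert-butyl(dimethyl)silyl]oxy}-5-(1-{[tert-butyl(dimethyl)silyl]oxy}ethenyl)-1-benzofuran-2-yl]{[(2S)-4-iodo-2-(7-methoxy-2,2-dimethyl-2H-chromen-6-yl)pentan-2-yl]oxy}dimethylsilane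
Product: 19 {[(2S,4S)-4-[6-{[tert-butyl(dimethyl)silyl]oxy}-5-(1-{[tert-butyl(dimethyl)silyl]oxy}ethenyl)-1-benzofuran-2-yl]-2-(7-methoxy-2,2-dimethyl-2H-chromen-6-yl)pentan-2-yl]oxy}(methoxy)dimethylsilane
Conditions: fac-Ir(ppy)3 (2 mol %), 2,6-lutidine (2 equiv), MeOH (10 equiv), MeCN (0.01 M, degassed), blue LEDs (450 nm), 25 °C
Reagents that add atoms: methanol, CO
Why: Proposed new method: photoexcited fac-Ir(ppy)3 reduces the C–I bond of either iodide epimer of 18 to one planar secondary radical, which attacks C2 of the furan ring (ipso to silicon) through a six-membered transition state; the resulting spiro C3 radical, benzylic to the benzo ring and para to its O-silyl group, is oxidised by the tetravalent iridium formed in the first event to a β-silyl cation, and loss of silicon to methanol/2,6-lutidine restores the benzofuran, so that the heteroaryl group moves from silicon to carbon in a redox-neutral 1,5 shift. The closest known reaction types are the tin-hydride-mediated stereoselective radical 1,5-aryl migration from silicon to carbon in arylsilyl ethers of γ-halo alcohols and the photoredox alkylation of heteroarenes with unactivated alkyl halides that ends by oxidation and rearomatisation; the oxidative ending is chosen because expulsion of a silyl radical from a dihydrobenzofuranyl radical is estimated to be too endothermic to carry a tin hydride chain. No ring is left in the product: the transient 1-oxa-2-silacyclohexane closes in the 6-exo-trig mode at the ipso carbon and opens again when silicon is lost. The new methine stereocenter is controlled by the tertiary carbinol center through a chair-like transition state in which the methyl group on the radical carbon and the large 2,4-dioxygenated aryl group on the carbinol carbon are equatorial and the carbinol methyl group is axial, which corresponds to the (2S,4S) product. The step needs ipso attack at C2 instead of attack at C3 or simple reduction, and this is secured by the enol-ether-like C2=C3 bond (attack at C2 gives the stabilised benzylic radical), by the six- against seven-membered ring size and by high dilution in the absence of a hydrogen donor.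

Step 10
Reactants: 19 {[(2S,4S)-4-[6-{[tert-butyl(dimethyl)silyl]oxy}-5-(1-{[tert-butyl(dimethyl)silyl]oxy}ethenyl)-1-benzofuran-2-yl]-2-(7-methoxy-2,2-dimethyl-2H-chromen-6-yl)pentan-2-yl]oxy}(methoxy)dimethylsilane
Product: 20 1-{6-hydroxy-2-[(2S,4S)-4-hydroxy-4-(7-methoxy-2,2-dimethyl-2H-chromen-6-yl)pentan-2-yl]-1-benzofuran-5-yl}ethan-1-one (target)
Conditions: Bu4NF (5 equiv), AcOH (5 equiv), THF, 0 → 20 °C
Reagents that add atoms: none
Why: Fluoride cleaves the Si–O bonds of the dialkoxysilane, the aryl silyl ether and the silyl enol ether (which gives the methyl ketone on protonation), and buffering with acetic acid should keep the ionisable tertiary benzylic alcohol and the chromene intact.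

**Compound list**

1 | 1-(2,4-dihydroxyphenyl)ethan-1-one | CC(=O)c1ccc(O)cc1O | starting material
2 | 1-(2,4-dihydroxy-5-iodophenyl)ethan-1-one | CC(=O)c1cc(I)c(O)cc1O | intermediate
3 | ethynyltrimethylsilane | C#C[Si](C)(C)C | starting material
4 | 1-{2,4-dihydroxy-5-[(trimethylsilyl)ethynyl]phenyl}ethan-1-one (not isolated) | CC(=O)c1cc(C#C[Si](C)(C)C)c(O)cc1O | intermediate
5 | 1-(6-hydroxy-1-benzofuran-5-yl)ethan-1-one | CC(=O)c1cc2ccoc2cc1O | intermediate
6 | tert-butyl{[5-(1-{[tert-butyl(dimethyl)silyl]oxy}ethenyl)-1-benzofuran-6-yl]oxy}dimethylsilane | C=C(O[Si](C)(C)C(C)(C)C)c1cc2ccoc2cc1O[Si](C)(C)C(C)(C)C | intermediate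
7 | 1-(4-hydroxy-2-methoxyphenyl)ethan-1-one | CC(=O)c1ccc(O)cc1OC | starting material
8 | 3-methylbut-2-enal | CC(C)=CC=O | starting material
9 | 1-(7-methoxy-2,2-dimethyl-2H-chromen-6-yl)ethan-1-one | COc1cc2c(cc1C(C)=O)C=CC(C)(C)O2 | intermediate
10 | dipropan-2-yl prop-2-en-1-ylboronate | C=CCB(OC(C)C)OC(C)C | starting material
11 | (2S)-2-(7-methoxy-2,2-dimethyl-2H-chromen-6-yl)pent-4-en-2-ol | COc1cc2c(cc1[C@@](C)(O)CC=C)C=CC(C)(C)O2 | intermediate
12 | {[(2S)-2-(7-methoxy-2,2-dimethyl-2H-chromen-6-yl)pent-4-en-2-yl]oxy}dimethylsilane (not isolated) | COc1cc2c(cc1[C@@](C)(O[SiH](C)C)CC=C)C=CC(C)(C)O2 | intermediate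
13 | (5S)-5-(7-methoxy-2,2-dimethyl-2H-chromen-6-yl)-2,2,3,5-tetramethyl-1,2-oxasilolane, both C3 epimers (not isolated) | COc1cc2c(cc1[C@@](C)(O[Si]3(C)C)CC3C)C=CC(C)(C)O2 | intermediate
14 | (2S)-2-(7-methoxy-2,2-dimethyl-2H-chromen-6-yl)pentane-2,4-diol, both C4 epimers | COc1cc2c(cc1[C@@](C)(O)CC(C)O)C=CC(C)(C)O2 | intermediate
15 | (2S)-4-iodo-2-(7-methoxy-2,2-dimethyl-2H-chromen-6-yl)pentan-2-ol, both C4 epimers | COc1cc2c(cc1[C@@](C)(O)CC(C)I)C=CC(C)(C)O2 | intermediate
16 | chloro{[(2S)-4-iodo-2-(7-methoxy-2,2-dimethyl-2H-chromen-6-yl)pentan-2-yl]oxy}dimethylsilane (not isolated) | COc1cc2c(cc1[C@@](C)(O[Si](C)(C)Cl)CC(C)I)C=CC(C)(C)O2 | intermediate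
17 | [6-{[tert-butyl(dimethyl)silyl]oxy}-5-(1-{[tert-butyl(dimethyl)silyl]oxy}ethenyl)-1-benzofuran-2-yl]lithium (not isolated) | [Li]c1cc2cc(C(=C)O[Si](C)(C)C(C)(C)C)c(O[Si](C)(C)C(C)(C)C)cc2o1 | intermediate
18 | [6-{[tert-butyl(dimethyl)silyl]oxy}-5-(1-{[tert-butyl(dimethyl)silyl]oxy}ethenyl)-1-benzofuran-2-yl]{[(2S)-4-iodo-2-(7-methoxy-2,2-dimethyl-2H-chromen-6-yl)pentan-2-yl]oxy}dimethylsilane, both C4 epimers | COc1cc2c(cc1[C@@](C)(O[Si](C)(C)c1cc3cc(C(=C)O[Si](C)(C)C(C)(C)C)c(O[Si](C)(C)C(C)(C)C)cc3o1)CC(C)I)C=CC(C)(C)O2 | intermediate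
19 | {[(2S,4S)-4-[6-{[tert-butyl(dimethyl)silyl]oxy}-5-(1-{[tert-butyl(dimethyl)silyl]oxy}ethenyl)-1-benzofuran-2-yl]-2-(7-methoxy-2,2-dimethyl-2H-chromen-6-yl)pentan-2-yl]oxy}(methoxy)dimethylsilane | COc1cc2c(cc1[C@@](C)(O[Si](C)(C)OC)C[C@H](C)c1cc3cc(C(=C)O[Si](C)(C)C(C)(C)C)c(O[Si](C)(C)C(C)(C)C)cc3o1)C=CC(C)(C)O2 | intermediate
20 | 1-{6-hydroxy-2-[(2S,4S)-4-hydroxy-4-(7-methoxy-2,2-dimethyl-2H-chromen-6-yl)pentan-2-yl]-1-benzofuran-5-yl}ethan-1-one | COc1cc2c(cc1[C@@](C)(O)C[C@H](C)c1cc3cc(C(C)=O)c(O)cc3o1)C=CC(C)(C)O2 | target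

**Step count and risks**

Total step count: 10 (steps 1–3 benzofuran half, steps 4–7 chromene half, steps 8–10 tethering, key step and deprotection).
Longest linear sequence: 7 steps (steps 4–10, from 7 to 20).

Steps most likely to fail:

1. Step 9. The spiro radical may be reduced or capture a hydrogen atom before it is oxidised, so that the furan ring is not restored. Electron transfer to the unactivated C–I bond may be slow. The ipso attack may show poor facial selectivity, because a methyl and an aryl group compete for the equatorial site on the fully substituted carbinol carbon. The fallback uses known chemistry, sets out from 15 and 6 and comes back at 20. Silylation of 15 (Et3SiOTf, 2,6-lutidine) gives triethylsilyl ether F1. Copper-catalysed borylation of the secondary iodide (CuI, PPh3, LiOMe, B2pin2, DMF) gives the pinacol boronic ester as two epimers at the boron-bearing carbon, and the (2S,4S) boronic ester F2 is separated by chromatography. F2 is added at −78 °C to 17 (made from 6 as in step 8) to form the heteroaryl boronate complex. N-Bromosuccinimide then brominates C3 of the furan ring, the secondary alkyl group migrates from boron to C2 with retention, and boron and bromide are lost; this enantiospecific, transition-metal-free coupling of a secondary boronic ester with a lithiated benzofuran gives the coupled triethylsilyl ether F3. Bu4NF/AcOH removes the three silyl groups and gives 20.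

2. Step 5. Conversion or enantioselectivity may be low, because the ketone is deactivated by two oxygen donors and its ortho methoxy group can disturb the closed transition state. The fallback sets out from 9 and comes back at 11. Corey–Bakshi–Shibata reduction ((S)-methyl oxazaborolidine, BH3·SMe2) gives (R) secondary alcohol F4, and N,N-diisopropylcarbamoyl chloride/Et3N gives carbamate F5. s-BuLi (Et2O, −78 °C) lithiates the benzylic position with retention, and allylboronic acid pinacol ester is added. The boronate complex rearranges by stereospecific 1,2-migration to tertiary boronic ester F6, which is oxidised in the same flask (NaOH, H2O2, retention) to 11.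

3. Step 7. The free tertiary 2,4-dioxygenated benzylic alcohol may ionise and dehydrate, or take part as a neighbouring group, while the secondary hydroxyl is activated. The fallback sets out from 11 and 6 and comes back at 18; the tether is put on before the halide is made. Wacker oxidation of 11 (PdCl2, CuCl, O2, DMF/H2O) gives β-hydroxy ketone F7. Compound 6 is lithiated (LiN(iPr)2, THF, −78 °C) and quenched with excess Me2SiCl2 to give chlorosilane F8, which silylates F7 (imidazole, DMF) to tethered ketone F9. NaBH4 (MeOH, 0 °C) reduces the ketone to tethered alcohol F10 (either epimer), and Appel iodination (I2, PPh3, imidazole), now with the tertiary oxygen blocked, gives 18.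

**Further compounds**

F1 | step 9 | triethyl{[(2S)-4-iodo-2-(7-methoxy-2,2-dimethyl-2H-chromen-6-yl)pentan-2-yl]oxy}silane | COc1cc2c(cc1[C@@](C)(O[Si](CC)(CC)CC)CC(C)I)C=CC(C)(C)O2
F2 | step 9 | triethyl{[(2S,4S)-2-(7-methoxy-2,2-dimethyl-2H-chromen-6-yl)-4-(4,4,5,5-tetramethyl-1,3,2-dioxaborolan-2-yl)pentan-2-yl]oxy}silane | COc1cc2c(cc1[C@@](C)(O[Si](CC)(CC)CC)C[C@H](C)B1OC(C)(C)C(C)(C)O1)C=CC(C)(C)O2
F3 | step 9 | {[(2S,4S)-4-[6-{[tert-butyl(dimethyl)silyl]oxy}-5-(1-{[tert-butyl(dimethyl)silyl]oxy}ethenyl)-1-benzofuran-2-yl]-2-(7-methoxy-2,2-dimethyl-2H-chromen-6-yl)pentan-2-yl]oxy}triethylsilane | COc1cc2c(cc1[C@@](C)(O[Si](CC)(CC)CC)C[C@H](C)c1cc3cc(C(=C)O[Si](C)(C)C(C)(C)C)c(O[Si](C)(C)C(C)(C)C)cc3o1)C=CC(C)(C)O2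
F4 | step 5 | (1R)-1-(7-methoxy-2,2-dimethyl-2H-chromen-6-yl)ethan-1-ol | COc1cc2c(cc1[C@@H](C)O)C=CC(C)(C)O2
F5 | step 5 | (1R)-1-(7-methoxy-2,2-dimethyl-2H-chromen-6-yl)ethyl N,N-di(propan-2-yl)carbamate | COc1cc2c(cc1[C@@H](C)OC(=O)N(C(C)C)C(C)C)C=CC(C)(C)O2
F6 | step 5 | 2-[(2R)-2-(7-methoxy-2,2-dimethyl-2H-chromen-6-yl)pent-4-en-2-yl]-4,4,5,5-tetramethyl-1,3,2-dioxaborolane | COc1cc2c(cc1[C@@](C)(B3OC(C)(C)C(C)(C)O3)CC=C)C=CC(C)(C)O2
F7 | step 7 | (4S)-4-hydroxy-4-(7-methoxy-2,2-dimethyl-2H-chromen-6-yl)pentan-2-one | COc1cc2c(cc1[C@@](C)(O)CC(C)=O)C=CC(C)(C)O2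
F8 | step 7 | [6-{[tert-butyl(dimethyl)silyl]oxy}-5-(1-{[tert-butyl(dimethyl)silyl]oxy}ethenyl)-1-benzofuran-2-yl]chlorodimethylsilane | C=C(O[Si](C)(C)C(C)(C)C)c1cc2cc([Si](C)(C)Cl)oc2cc1O[Si](C)(C)C(C)(C)C
F9 | step 7 | (4S)-4-({[6-{[tert-butyl(dimethyl)silyl]oxy}-5-(1-{[tert-butyl(dimethyl)silyl]oxy}ethenyl)-1-benzofuran-2-yl]dimethylsilyl}oxy)-4-(7-methoxy-2,2-dimethyl-2H-chromen-6-yl)pentan-2-one | COc1cc2c(cc1[C@@](C)(O[Si](C)(C)c1cc3cc(C(=C)O[Si](C)(C)C(C)(C)C)c(O[Si](C)(C)C(C)(C)C)cc3o1)CC(C)=O)C=CC(C)(C)O2
F10 | step 7 | (4S)-4-({[6-{[tert-butyl(dimethyl)silyl]oxy}-5-(1-{[tert-butyl(dimethyl)silyl]oxy}ethenyl)-1-benzofuran-2-yl]dimethylsilyl}oxy)-4-(7-methoxy-2,2-dimethyl-2H-chromen-6-yl)pentan-2-ol, both C2 epimers | COc1cc2c(cc1[C@@](C)(O[Si](C)(C)c1cc3cc(C(=C)O[Si](C)(C)C(C)(C)C)c(O[Si](C)(C)C(C)(C)C)cc3o1)CC(C)O)C=CC(C)(C)O2
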